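Count the delays first.

| flask | substrate | coupling partner | time | remark |
|---|---|---|---|---|
| red | 0.050 M (fed, over 2.50 d) | 0.100 M | 2.5 d | all but substrate at the start; substrate goes in evenly over 2.50 d, the run ends at 2.5 d |
| amber | 0.050 M | 0.100 M | 2.5 d | a closed flask charged with all of it at once and left for 2.5 d |
| ochre | 0.050 M | 0.100 M (fed, over 2.50 d) | 2.5 d | a stirred flask in which coupling partner is dosed at a steady rate over 2.50 d without added volume, worked up at 2.5 d |
| green | 0.050 M | 0.100 M |  | one stirred flow tank at steady state, fed with the mixture as stated, mean residence time 2.5 d |

- the set-up with the highest amount of target at the outlet or at the end, in percent of the substrate put in ("none" if the first two lie within 2 percentage points) (red / amber / ochre / green / none)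
- amount of target at the outlet or at the end, in percent of the substrate put in, red
- amount of target at the outlet or at the end, in percent of the substrate put in, amber
- amount of target at the outlet or at the end, in percent of the substrate put in, ochre
- amount of target at the outlet or at the end, in percent of the substrate put in, green

- percentages count the substrate that a species holds: one side product B counts as two
- the stated concentrations are those of everything mixed, before any reaction; amounts are the same in each set-up
- the feed brings no volume worth counting
- run time (red): 2.5 d

    substrate + coupling partner ⇌ intermediate A (K1 = 10 M⁻¹, k1 = 0.0014 M⁻¹ s⁻¹)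
    substrate + coupling partner → intermediate B (k2 = 4.1 × 10⁻⁴ M⁻¹ s⁻¹)
    intermediate B → side product A (k3 = 3.6 × 10⁻⁶ s⁻¹)
    intermediate B → intermediate C (k4 = 5.2 × 10⁻⁵ s⁻¹)
    intermediate B ⇌ intermediate D (K5 = 2.1, k5 = 1.3 × 10⁻⁴ s⁻¹)
    intermediate C → target (k6 = 1.0 × 10⁻⁵ s⁻¹)
    intermediate C → side product A (k7 = 2.4 × 10⁻⁵ s⁻¹)
    substrate + target → side product B (k8 = 1.6 × 10⁻⁴ M⁻¹ s⁻¹)

**Three delays.** We reckon by hand with a chain of three pools, and we set step 8 aside. Step 1 has a shorter half-life than step 2, and the forward step 5 runs faster than the two exits of intermediate B, so we treat both as equilibria. We replace the falling [coupling partner] by its mean, 0.0750 M. The substrate pool then decays pseudo-first-order, with mean delay 0.659 d, intermediate A included. Intermediates B and D together give 0.645 d, and intermediate C gives 0.340 d. The sum is 1.64 d.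

**Chain number.** Dividing the run time by this sum gives the chain number, 1.52: how many whole passages of the chain the run allows. The branches at intermediates B and C cap target at 27.5%. Treated as one step with the same mean delay, amber gives 21.5%.

**Testing it.** In red and ochre the dose lasts the whole run. Averaging over the portions gives 13.4% for red and 13.4% for ochre. Placing the whole dose at its mean arrival, half of the dosing time, gives 14.6%, and that gap is the error of the mean. For green, one number gives 16.6%, but taking the three delays stage by stage gives 15.2%, so the tank needs the delays separately. Our choice is amber.

**The forecast.** It names amber, with 10.3% for red, 21% for amber, 10.5% for ochre and 11.8% for green, reasoning “so the set-up that gets material in earliest wins”. Its figures for red, ochre and green lie below ours.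

**The result.** The best is amber: red gives 10.5%, amber 20.3%, ochre 12.1% and green 11.6%. The forecast's choice fails once a rival comes within 2 percentage points of amber, for the answer then reads none; ochre, the nearest, stands 8.2 points behind. Its percentages could also miss with amber still first: amber itself moves by 5 points at a time of 1.72 d or at 0.0605 M of coupling partner. Amber reaches 73.8% of the cap, where the chain number promised 78.1%. Red read at 4.0 d, counted from mean arrival, has a chain number of 1.67, which promises 22.3%, and that flask holds 20.0% of target.

The constants used here are assumed; the rest is arithmetic.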